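**Assumption:** the target SMILES has no stereocentre and no stereogenic double bond, so the compound is achiral; "single enantiomer" is read as this one compound and no stereocontrol is needed.

## Retrosynthetic overview

1. 13 ⇐ 12 (same-pot methanolysis of acetate and aryl silyl ether) ⇐ benzylic CH2–CH2 bond: aldehyde 9, used through its N–H hydrazone 11 as a benzylic carbanion (carbonyl carbon with reversed polarity, N2 as traceless leaving group), plus benzylic chloride 10.
2. 9 ⇐ ortho-prenyl phenol 7 + prenal 6 by condensation and oxa-6π electrocyclisation; the silyl group blocks the second oxygen, so the pyran can only close onto the oxygen next to the prenyl group.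
3. 7 ⇐ tert-prenyl ether 5 by aromatic Claisen rearrangement, steered to C2 by the meta-formyl and meta-silyloxy groups.
4. 5 ⇐ 3,5-dihydroxybenzaldehyde 1 by mono-silylation, copper-catalysed O-alkylation with 3 and semi-hydrogenation.
5. Ring order: both benzene rings are bought; the pyran ring is the only ring made (step 4), before the fragment coupling (step 5).

## Route

Step 1
Reactants: 1 3,5-dihydroxybenzaldehyde
Product: 2 3-[(tert-butyldimethylsilyl)oxy]-5-hydroxybenzaldehyde
Conditions: 1 (1.5 equiv), TBSCl (1.0 equiv), imidazole (1.2 equiv), DMF, 0 °C to 23 °C; excess 1 recovered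
Reagents that add atoms: tert-butyldimethylsilyl chloride (TBSCl), CC(C)(C)[Si](C)(C)Cl
Why: Imidazole-mediated silylation of one of two equivalent phenols, where the cheap diol in excess makes the statistical mono-silyl ether the main silylated product and leaves one phenol free (no stereocentre).

Step 2
Reactants: 2 3-[(tert-butyldimethylsilyl)oxy]-5-hydroxybenzaldehyde; 3 3-chloro-3-methylbut-1-yne
Product: 4 3-[(tert-butyldimethylsilyl)oxy]-5-[(2-methylbut-3-yn-2-yl)oxy]benzaldehyde
Conditions: 3 (1.5 equiv), CuCl2 (1 mol %), DBU (1.5 equiv), MeCN, 0 °C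
Reagents that add atoms: none
Why: Copper-catalysed propargylic etherification (copper acetylide/allenylidene pathway) joins a tertiary propargylic chloride to a phenol at 0 °C, where aldehyde and aryl silyl ether are untouched.

Step 3
Reactants: 4 3-[(tert-butyldimethylsilyl)oxy]-5-[(2-methylbut-3-yn-2-yl)oxy]benzaldehyde
Product: 5 3-[(tert-butyldimethylsilyl)oxy]-5-[(2-methylbut-3-en-2-yl)oxy]benzaldehyde
Conditions: H2 (1 atm), Pd/CaCO3 poisoned with Pb(OAc)2 (5 wt % Pd), quinoline, EtOAc, 23 °C, stopped after 1 equiv H2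
Reagents that add atoms: none
Why: Poisoned-palladium semi-hydrogenation (Lindlar reduction) stops at the terminal alkene and gives the 1,1-dimethylallyl aryl ether whose Claisen shift delivers an unrearranged prenyl group, with aldehyde and silyl ether inert.

Step 4
Reactants: 5 3-[(tert-butyldimethylsilyl)oxy]-5-[(2-methylbut-3-en-2-yl)oxy]benzaldehyde; 6 3-methylbut-2-enal (prenal)
Product: 9 5-[(tert-butyldimethylsilyl)oxy]-2,2-dimethyl-8-(3-methylbut-2-en-1-yl)-2H-chromene-7-carbaldehyde, via ortho-prenyl phenol 7 (not isolated), via ortho-quinone methide 8 (not isolated)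
Conditions: xylenes, 135 °C, 2 h; then 6 (2.0 equiv), ethylenediammonium diacetate (20 mol %), 140 °C
Reagents that add atoms: none
Why: Aromatic Claisen rearrangement ([3,3]) of the tert-prenyl ether goes to C2, the ortho carbon next to the formyl group and para to the silyloxy group (both meta substituents steer there), and freed phenol 7, whose only open ortho carbon is C4, then condenses with prenal under ammonium acetate catalysis to ortho-quinone methide 8, which closes by oxa-6π electrocyclisation (chromenylation) onto the one unprotected oxygen, the one flanked by the prenyl group.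

Step 5
Reactants: 9 5-[(tert-butyldimethylsilyl)oxy]-2,2-dimethyl-8-(3-methylbut-2-en-1-yl)-2H-chromene-7-carbaldehyde; 10 4-(chloromethyl)phenyl acetate
Product: 13 7-[2-(4-hydroxyphenyl)ethyl]-2,2-dimethyl-8-(3-methylbut-2-en-1-yl)-2H-chromen-5-ol, via N–H hydrazone 11 (not isolated), via protected bibenzyl 12 (not isolated)
Conditions: N2H4·H2O (1.2 equiv), THF, 23 °C, then evaporation (PhMe azeotrope); 10 (1.5 equiv), Ni(cod)2 (10 mol %), 4,4'-di-tert-butyl-2,2'-bipyridine (12 mol %), K3PO4 (2.0 equiv), THF, 60 °C; then K2CO3 (50 mol %), MeOH, 23 °C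
Reagents that add atoms: none
Why: Proposed new method: N–H hydrazone 11 serves as a benzylic carbanion equivalent of aldehyde 9 (Wolff–Kishner-type polarity reversal), zerovalent nickel inserts into the benzylic C–Cl bond of 10, the deprotonated hydrazone binds through nitrogen, tautomerises to the diazenyl form and loses N2 to give a dibenzylnickel species that reductively eliminates the CH2–CH2 bond, the closest known reaction type being nickel-catalysed deoxygenative cross-coupling of aldehyde N–H hydrazones with alkyl and aryl halides, after which carbonate-catalysed methanolysis of 12 removes the aryl acetate and the aryl silyl ether in the same pot.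

## Compound list

1 | 3,5-dihydroxybenzaldehyde | O=Cc1cc(O)cc(O)c1 | starting material
2 | 3-[(tert-butyldimethylsilyl)oxy]-5-hydroxybenzaldehyde | O=Cc1cc(O)cc(O[Si](C)(C)C(C)(C)C)c1 | intermediate
3 | 3-chloro-3-methylbut-1-yne | C#CC(C)(C)Cl | starting material
4 | 3-[(tert-butyldimethylsilyl)oxy]-5-[(2-methylbut-3-yn-2-yl)oxy]benzaldehyde | O=Cc1cc(OC(C)(C)C#C)cc(O[Si](C)(C)C(C)(C)C)c1 | intermediate
5 | 3-[(tert-butyldimethylsilyl)oxy]-5-[(2-methylbut-3-en-2-yl)oxy]benzaldehyde | O=Cc1cc(OC(C)(C)C=C)cc(O[Si](C)(C)C(C)(C)C)c1 | intermediate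
6 | 3-methylbut-2-enal (prenal) | CC(C)=CC=O | starting material
7 | 5-[(tert-butyldimethylsilyl)oxy]-3-hydroxy-2-(3-methylbut-2-en-1-yl)benzaldehyde | O=Cc1cc(O[Si](C)(C)C(C)(C)C)cc(O)c1CC=C(C)C | intermediate
8 | (6Z)-5-[(tert-butyldimethylsilyl)oxy]-3-formyl-2-(3-methylbut-2-en-1-yl)-6-(3-methylbut-2-en-1-ylidene)cyclohexa-2,4-dien-1-one | CC(C)=C/C=C1\C(=O)C(CC=C(C)C)=C(C=O)C=C1O[Si](C)(C)C(C)(C)C | intermediate
9 | 5-[(tert-butyldimethylsilyl)oxy]-2,2-dimethyl-8-(3-methylbut-2-en-1-yl)-2H-chromene-7-carbaldehyde | CC(C)=CCc1c(C=O)cc(O[Si](C)(C)C(C)(C)C)c2c1OC(C)(C)C=C2 | intermediate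
10 | 4-(chloromethyl)phenyl acetate | CC(=O)Oc1ccc(CCl)cc1 | starting material
11 | (E)-{[5-[(tert-butyldimethylsilyl)oxy]-2,2-dimethyl-8-(3-methylbut-2-en-1-yl)-2H-chromen-7-yl]methylidene}hydrazine | CC(C)=CCc1c(/C=N/N)cc(O[Si](C)(C)C(C)(C)C)c2c1OC(C)(C)C=C2 | intermediate
12 | 4-{2-[5-[(tert-butyldimethylsilyl)oxy]-2,2-dimethyl-8-(3-methylbut-2-en-1-yl)-2H-chromen-7-yl]ethyl}phenyl acetate | CC(C)=CCc1c(CCc2ccc(OC(C)=O)cc2)cc(O[Si](C)(C)C(C)(C)C)c2c1OC(C)(C)C=C2 | intermediate
13 | 7-[2-(4-hydroxyphenyl)ethyl]-2,2-dimethyl-8-(3-methylbut-2-en-1-yl)-2H-chromen-5-ol | CC(C)=CCc1c(CCc2ccc(O)cc2)cc(O)c2c1OC(C)(C)C=C2 | target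

## Step count and risks

Total step count: 5. Longest linear sequence: 5 steps (1 to 13); compounds 3, 6 and 10 are bought.

**Step 5 (most likely to fail).** The hydrazone may be benzylated or acetylated on nitrogen, form the azine, or be reduced to the 7-methyl compound. Chloride 10 may homocouple, or lose its acetate early and polymerise through the quinone methide. The silyl ether may be cleaved by hydrazine, after which the free phenol would be O-benzylated.
Fallback, setting out from 9: hydrazone 11 is made as before and added instead to the carbonyl group of purchased 4-[(tert-butyldimethylsilyl)oxy]benzaldehyde (O=Cc1ccc(O[Si](C)(C)C(C)(C)C)cc1). Conditions are [RuCl2(p-cymene)]2 (1.5 mol %), 1,2-bis(dimethylphosphino)ethane (3 mol %) and K3PO4 (25 mol %) in THF at 45 °C. This polarity-reversed carbonyl addition loses N2 and gives the racemic carbinol 2-{5-[(tert-butyldimethylsilyl)oxy]-2,2-dimethyl-8-(3-methylbut-2-en-1-yl)-2H-chromen-7-yl}-1-{4-[(tert-butyldimethylsilyl)oxy]phenyl}ethan-1-ol F1. NaH, CS2 and then MeI in THF at 0 °C convert it into the S-methyl xanthate F2. Bu3SnH with Et3B and air in toluene at 23 °C (Barton–McCombie deoxygenation, which avoids a benzylic cation next to the prenyl group) gives the bis-silyl bibenzyl F3. K2CO3 in MeOH then removes both silyl groups, and the route is rejoined at 13.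

**Step 4.** The Claisen shift may partly go to C4. The condensation takes place at a carbon flanked by the bulky silyloxy group and may be slow. The silyl ether or the ortho-prenyl aldehyde (carbonyl-ene cyclisation) may suffer at 140 °C.
Fallback, setting out from 5: 5 is heated alone in toluene at 110 °C and phenol 7 is isolated. Its one free phenol is etherified with 3 (CuCl2, DBU, MeCN, 0 °C) to the aryl propargyl ether 5-[(tert-butyldimethylsilyl)oxy]-3-[(2-methylbut-3-yn-2-yl)oxy]-2-(3-methylbut-2-en-1-yl)benzaldehyde F4. Heating F4 in xylenes at 140 °C brings about the propargyl Claisen rearrangement to C4 (C2 is blocked), a 1,5-hydrogen shift and oxa-6π ring closure. This gives 9, where the route is rejoined.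

**Step 1.** Mono-silylation of a symmetric diol is statistical, and bis-silylation or silyl scrambling can lower the yield further.
Fallback, setting out from 1: both phenols are silylated (TBSCl 2.2 equiv, imidazole, DMF) to 3,5-bis[(tert-butyldimethylsilyl)oxy]benzaldehyde F5. One silyl group is then removed with K2CO3 (20 mol %) in MeOH at 0 °C, where the first phenoxide formed slows loss of the second group. The route is rejoined at 2.

Further compounds
F1 | step 5 | 2-{5-[(tert-butyldimethylsilyl)oxy]-2,2-dimethyl-8-(3-methylbut-2-en-1-yl)-2H-chromen-7-yl}-1-{4-[(tert-butyldimethylsilyl)oxy]phenyl}ethan-1-ol (racemic) | CC(C)=CCc1c(CC(O)c2ccc(O[Si](C)(C)C(C)(C)C)cc2)cc(O[Si](C)(C)C(C)(C)C)c2c1OC(C)(C)C=C2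
F2 | step 5 | O-(2-{5-[(tert-butyldimethylsilyl)oxy]-2,2-dimethyl-8-(3-methylbut-2-en-1-yl)-2H-chromen-7-yl}-1-{4-[(tert-butyldimethylsilyl)oxy]phenyl}ethyl) S-methyl carbonodithioate (racemic) | CC(C)=CCc1c(CC(OC(=S)SC)c2ccc(O[Si](C)(C)C(C)(C)C)cc2)cc(O[Si](C)(C)C(C)(C)C)c2c1OC(C)(C)C=C2
F3 | step 5 | tert-butyl{4-[2-(5-[(tert-butyldimethylsilyl)oxy]-2,2-dimethyl-8-(3-methylbut-2-en-1-yl)-2H-chromen-7-yl)ethyl]phenoxy}dimethylsilane | CC(C)=CCc1c(CCc2ccc(O[Si](C)(C)C(C)(C)C)cc2)cc(O[Si](C)(C)C(C)(C)C)c2c1OC(C)(C)C=C2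
F4 | step 4 | 5-[(tert-butyldimethylsilyl)oxy]-3-[(2-methylbut-3-yn-2-yl)oxy]-2-(3-methylbut-2-en-1-yl)benzaldehyde | O=Cc1cc(O[Si](C)(C)C(C)(C)C)cc(OC(C)(C)C#C)c1CC=C(C)C
F5 | step 1 | 3,5-bis[(tert-butyldimethylsilyl)oxy]benzaldehyde | O=Cc1cc(O[Si](C)(C)C(C)(C)C)cc(O[Si](C)(C)C(C)(C)C)c1
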